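The readings were computed with made-up constants, and the scatter is random.

The midnight run, this same flask followed up to 12.0 h, is what I have to work from:

common to all: starting material 0.020 M; gas 7.1 mM (held)

|  | second nucleophile | remark | time |
|---|---|---|---|
| midnight | 1.2 equiv | the very flask that is asked about, followed so far |  |
| flask | 1.20 equiv |  | 40 h |

midnight run (percent of the starting material charged)

| time / h | other capture product / % | target / % |
|---|---|---|
| 2.50 | 13.4 | 0.7 |
| 5.00 | 23.2 | 1.0 |
| 8.00 | 35.2 | 0.7 |
| 10.0 | 40.4 | 1.0 |
| 12.0 | 46.4 | 1.2 |

(each reading ± 0.5 percentage points)

* share of other capture product in other capture product plus target at 15 min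
* share of other capture product in other capture product plus target at 40 h

Its last reading gives 0.0539 h⁻¹ for the capture constant, minus the logarithm of the fraction of charge not yet captured, over the time. The reading at 5.00 h gives about the same, 0.0554 h⁻¹, although by 12.0 h the other capture product reading puts the second nucleophile at about 61.3% of its charge, so I read starting material to intermediate as the rate-limiting step and integrate that first-order rate.

At 40 h the captured fraction is then 88.4%, less than the 1.20 equiv of second nucleophile, and if I charge all of that capture to second nucleophile, counting nothing for the part that goes through first nucleophile, my estimate is that 26.3% of its charge stays. If target stays at its last reading, 1.2%, the share at 40 h is 98.6%. At 15 min I expect a share above the 95.0% read at 2.50 h, since first nucleophile starts undissolved.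

The weak link is that flat target. If its level follows its inflow, which goes with the starting material left over the second nucleophile left, with first nucleophile held as at 12.0 h, it falls to 0.516 of that reading, about half, and the share becomes 99.3%. I commit to the span between the two.

The forecast says 98% and 94%, lower than mine, on the ground that “the first nucleophile competes better late on”. The flask gives 99.9% and 98.7%.

    starting material ⇌ intermediate (K = 0.120, k = 0.0550 h⁻¹)
    first nucleophile + intermediate → target (k = 25000 L mol⁻¹ h⁻¹)
    second nucleophile + intermediate → other capture product (k = 1.70 × 10⁵ L mol⁻¹ h⁻¹)
    second nucleophile → decomposition product (k = 8.40 × 10⁻⁵ h⁻¹)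
    gas ⇌ first nucleophile, rate k5*(csat - [first nucleophile]) (kL = 0.270 h⁻¹)
    target ⇌ isomer of the product (K = 10.0, k = 0.130 h⁻¹)

In this flask 11.1% of the starting material stands at 40.0 h, against 11.6% by the capture constant. The neighbour flask, charged with 0.480 equiv of second nucleophile, holds 11.1% of starting material at the same time. Its second nucleophile can take 0.480 equiv of the 88.4% captured, which leaves 40.4% for first nucleophile. It ends with 0.0080% of its second nucleophile, 48.0% of other capture product, and 40.9% as target plus isomer of the product, of which target is 9.35%, so its share is 83.7%.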